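**Strategy.** The quinone ring (C1 carbonyl, C2–OH, C3–hexadecyl, C4 carbonyl, C5–OH, C6–H) is the bis-enol of a cyclohexane-1,2,4,5-tetraone, so C6 is the α-carbon of the C1 ketone and C5 an oxalyl acyl carbon. The route rests on disconnecting C5–C6: a Dieckmann-type Claisen closure of the acyclic trioxo ester CH3–CO–CO–CH(C16H33)–CO–CO2Et makes the six-membered ring and delivers the dihydroxyquinone at its final oxidation level, with no protecting group or redox step afterwards. This precursor, whose methyl group is C6 and whose ester carbon is C5, is assembled in two steps from stearoyl chloride, a 1-ethoxyvinylstannane (masked acetyl) and diethyl oxalate.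

Key step: step 3

Remark: ring atoms are numbered as in the drawn tautomer: C1 (C=O next to C6–H), C2 (C–OH), C3 (C–hexadecyl), C4 (C=O), C5 (C–OH), C6 (C–H). The target has no stereocentre; the C3 centres of 5 and 6 are enolisable, racemic and lost in the final enolisation.

**Step 1**
Reactants: 1 octadecanoyl chloride (stearoyl chloride); 2 tributyl(1-ethoxyvinyl)stannane
Product: 3 2-ethoxyicos-1-en-3-one
Conditions: PdCl2(PPh3)2 (2 mol %), toluene, 80 °C, Ar; chromatography on Et3N-deactivated silica
Reagents that add atoms: tributyl(1-ethoxyvinyl)stannane (2), CCCC[Sn](CCCC)(CCCC)C(=C)OCC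
Why: Stille acylation, in which oxidative addition of the acyl chloride to zerovalent palladium (formed from the divalent palladium precatalyst), transfer of the 1-ethoxyvinyl group from tin and reductive elimination should give the α-ethoxy enone, a masked 1,2-diketone carrying C6, C1, C2 and C3; no stereocentre is formed.

**Step 2**
Reactants: 3 2-ethoxyicos-1-en-3-one; 4 diethyl oxalate
Product: 6 ethyl 3-hexadecyl-2,4,5-trioxohexanoate, via ethyl 5-ethoxy-3-hexadecyl-2,4-dioxohex-5-enoate 5 (not isolated)
Conditions: LiN(SiMe3)2 (1.1 equiv), THF, −78 °C; (CO2Et)2 (1.5 equiv), −78 → 0 °C; then 2 M aq. HCl, THF, rt; extractive work-up, used crude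
Reagents that add atoms: diethyl oxalate (4), CCOC(=O)C(=O)OCC; water, O
Why: Enone 3 can enolise only at C4 (the other α-carbon is the vinyl carbon), so its lithium enolate should be C-acylated by diethyl oxalate at the future C3 in a crossed Claisen condensation driven by deprotonation of β-diketone 5, and the acidic quench then hydrolyses the 1-ethoxyvinyl enol ether to the methyl ketone; the C3 centre is enolisable and of no consequence.

**Step 3**
Reactants: 6 ethyl 3-hexadecyl-2,4,5-trioxohexanoate
Product: 8 3-hexadecyl-2,5-dihydroxy-1,4-benzoquinone (target), via 3-hexadecylcyclohexane-1,2,4,5-tetraone 7 (not isolated)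
Conditions: KOt-Bu (3.2 equiv), THF, 0 °C → rt, Ar; then 1 M aq. HCl; recrystallisation
Reagents that add atoms: none
Why: KOt-Bu should first remove the C3–H between the C2 and C4 carbonyls and then a C6–H of the C1 methyl ketone; the C6 enolate adds to the C5 ester carbonyl, ethoxide leaves, and tetraone 7 is deprotonated twice to the dipotassium salt of 8, a bis-vinylogous carboxylate whose formation makes the closure irreversible before acid liberates 8. This is an intramolecular Claisen (Dieckmann) condensation of a ketone enolate with an oxalyl ester, the six-ring counterpart of the oxalate double Claisen that gives cyclopentane-1,2,4-triones and the ring-closing half of the classical α-keto ester self-condensation to 3,6-dialkyl-2,5-dihydroxybenzoquinones. The quinone ring closes in a 6-(enolexo)-exo-trig mode. No stereocentre is created, and the enolisable C3 centre of 6 becomes sp2. The step needs acylation of C6 by C5 in preference to aldol addition of C6 to the C4 ketone (five-membered ring) and to retro-Claisen cleavage; the C3 enolate shields C2 and C4 from nucleophiles, the base is non-nucleophilic, aldol adducts can revert, and only the Claisen path ends in the doubly deprotonated quinone.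

**Compound list**
1 | octadecanoyl chloride (stearoyl chloride) | CCCCCCCCCCCCCCCCCC(=O)Cl | starting material
2 | tributyl(1-ethoxyvinyl)stannane | CCCC[Sn](CCCC)(CCCC)C(=C)OCC | starting material
3 | 2-ethoxyicos-1-en-3-one | C=C(OCC)C(=O)CCCCCCCCCCCCCCCCC | intermediate
4 | diethyl oxalate | CCOC(=O)C(=O)OCC | starting material
5 | ethyl 5-ethoxy-3-hexadecyl-2,4-dioxohex-5-enoate (racemic, enolisable C3; not isolated) | C=C(OCC)C(=O)C(CCCCCCCCCCCCCCCC)C(=O)C(=O)OCC | intermediate
6 | ethyl 3-hexadecyl-2,4,5-trioxohexanoate (racemic, enolisable C3; enol and hemiketal tautomers expected) | CC(=O)C(=O)C(CCCCCCCCCCCCCCCC)C(=O)C(=O)OCC | intermediate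
7 | 3-hexadecylcyclohexane-1,2,4,5-tetraone (transient tautomer of 8; not isolated) | CCCCCCCCCCCCCCCCC1C(=O)C(=O)CC(=O)C1=O | intermediate
8 | 3-hexadecyl-2,5-dihydroxy-1,4-benzoquinone (2-hexadecyl-3,6-dihydroxycyclohexa-2,5-diene-1,4-dione) | CCCCCCCCCCCCCCCCC1=C(O)C(=O)C=C(O)C1=O | target

**Total step count:** 3
**Longest linear sequence:** 3 steps (1 → 3 → 6 → 8)

**Steps most likely to fail**

1. Step 3 (key closure). The chain may fragment by retro-Claisen cleavage of the 2-alkyl-1,3-diketone, or the C6 enolate may be diverted into aldol addition to the C4 ketone or benzilic-type rearrangement of the C1/C2 diketone, before the Claisen closure occurs. Fallback: the fallback sets out from 3 and replaces the closure of a preassembled chain by a two-component annulation. Hydrolysis of the enol ether of 3 (1 M aq. HCl, THF, rt) should give icosane-2,3-dione F1. Slow addition of F1 to diethyl oxalate 4 and NaOEt in EtOH (0 °C → reflux, then aq. HCl) should then effect a double Claisen condensation that forms both C3–C4 and C5–C6 in one flask. The mono-acylated intermediate cyclises as it forms and is never isolated; whichever of the two bonds forms second closes the ring. The fallback comes back to the route at 8.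

2. Step 2. The cross-conjugated enolate of 3 may add in Michael fashion to unreacted 3, or the diketo enolate of 5 may close by oxa-Michael addition onto the ethoxyvinyl ketone (dihydropyranone formation) before the acidic unmasking. Fallback: the fallback sets out from 3 and exchanges the Michael-acceptor mask for a ketal. Acid-catalysed addition of ethanol across the enol ether (PPTS, EtOH, HC(OEt)3, rt) should give 2,2-diethoxyicosan-3-one F2. Crossed Claisen condensation of F2 with 4 (LiN(SiMe3)2, THF, −78 → 0 °C) should give ethyl 5,5-diethoxy-3-hexadecyl-2,4-dioxohexanoate F3. Ketal hydrolysis (CF3CO2H, H2O, CH2Cl2, rt) brings the fallback back to the route at 6.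

3. Step 1. The acyl-palladium intermediate may decarbonylate and undergo β-hydride elimination, or the acid-labile enol ether may be lost through protodestannylation or hydrolysis by adventitious HCl. Fallback: the fallback sets out from 1 and uses polar organolithium chemistry instead of palladium catalysis. Amidation (MeNH(OMe)·HCl, Et3N, CH2Cl2, 0 °C) should give N-methoxy-N-methyloctadecanamide F4. Addition of 1-ethoxyvinyllithium F5 (made from ethyl vinyl ether and t-BuLi, THF, −78 → 0 °C) to F4 at −78 °C, with a buffered quench, should give the ketone without over-addition and brings the fallback back to the route at 3.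

**Further compounds**
F1 | step 3 | icosane-2,3-dione | CC(=O)C(=O)CCCCCCCCCCCCCCCCC
F2 | step 2 | 2,2-diethoxyicosan-3-one | CC(OCC)(OCC)C(=O)CCCCCCCCCCCCCCCCC
F3 | step 2 | ethyl 5,5-diethoxy-3-hexadecyl-2,4-dioxohexanoate | CC(OCC)(OCC)C(=O)C(CCCCCCCCCCCCCCCC)C(=O)C(=O)OCC
F4 | step 1 | N-methoxy-N-methyloctadecanamide | CCCCCCCCCCCCCCCCCC(=O)N(C)OC
F5 | step 1 | 1-ethoxyvinyllithium | [Li]C(=C)OCC
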